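If the substrate charge rises with the free catalyst held at 0.50 mM, the target fraction read at 25 min falls in these flasks, and I watch that fall.

| flask | substrate | free catalyst | remark | time |
|---|---|---|---|---|
| south | 0.045 M | 0.50 mM | run made earlier |  |
| south-west | 0.78 M | 0.50 mM | run made earlier |  |
| Saturday's | 0.060 M | 0.50 mM |  | 25 min |
| Sunday's | 0.50 M | 0.50 mM |  | 25 min |
| Thursday's | 0.40 M | 0.50 mM |  | 25 min |
| Tuesday's | 1.0 M | 0.50 mM |  | 25 min |
| Monday's | 0.25 M | 0.50 mM |  | 25 min |

| south: time / min | south: target / % | south-west: time / min | south-west: target / % |
|---|---|---|---|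
| 1.50 | 3 | 4.00 | 5 |
| 5.00 | 12 | 8.00 | 9 |
| 8.00 | 17 | 12.0 | 13 |
| 15.0 | 28 | 15.0 | 11 |
| 20.0 | 36 | 20.0 | 11 |
| 25.0 | 36 | 25.0 | 14 |

(each reading ± 1.5 percentage points)

- the flasks by amount of target, in percent of the substrate charged, highest first, at 25 min (Saturday's / Sunday's / Thursday's / Tuesday's / Monday's)
- the same order at 1.5 h (Saturday's / Sunday's / Thursday's / Tuesday's / Monday's)
- the amount of target, in percent of the substrate charged of the flask you put first, at 25 min
- the amount of target, in percent of the substrate charged of the flask you put last, at 25 min

1. South reads 36% of its charge at 25 min. South-west reads 14%.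

2. Bound from above: I assume the fraction keeps falling as the charge rises. So Saturday's stays under 36%, and Tuesday's under 14%.

3. Bound from below: fraction times charge is greater in south-west than in south, and I assume it keeps rising with the charge. So Saturday's stays above 27.0%, and Tuesday's above 10.9%.

4. Tightening: I freeze the log of the fraction ratio over the log of the charge ratio, 0.331, the fall exponent. The upper bounds mean an exponent of 0, the lower ones 1. My reckoning gives Saturday's 32.7% and Tuesday's 12.9%. I rank the flasks by rising charge, and I keep that order at 1.5 h.

5. The forecast gives Saturday's > Monday's > Thursday's > Sunday's > Tuesday's, and Saturday's > Monday's > Thursday's > Sunday's > Tuesday's at 1.5 h, with 33% and 10.5%: “Every flask should reach its plateau by about 25 min”. Its top lies inside my bracket. Its low lies below mine by 0.40 percentage points, against a scatter of 1.5 points.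

6. The flasks give Saturday's > Monday's > Thursday's > Sunday's > Tuesday's, and Saturday's > Monday's > Thursday's > Sunday's > Tuesday's at 1.5 h, with 35.1% and 12.4%.

    target + free catalyst ⇌ isomer of the product + free catalyst, rate k1*[free catalyst]*[target] forward; the back reaction follows from the equilibrium constant (K = 1.10, k = 0.210 /M/s)
    2 substrate → self-condensation product (k = 0.00310 /M/s)
    substrate + free catalyst → spent catalyst (k = 0.00130 /M/s)
    substrate ⇌ target (K = 2.90, k = 4.70 × 10⁻⁴ /s)

Saturday's stands above 27.0% and below 36%. Tuesday's stands above 10.9% and below 14%. In Tuesday's, the first half-life of substrate by self-condensation, 2.69 min, is shorter than the 25 min of the forward step to target. In Saturday's, that first half-life is 44.8 min, longer than the forward 25 min.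

Now take Tuesday's flask recharged with 0.25 M: from 12.4%, the fall exponent gives 19.6%. The computed flask holds 24.2%.

Readings and results are calculated from invented constants, and the scatter is random.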